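Amounts first: teal, grey, blue and ochre each hold 0.068 M of substrate but 0.0340 M of partner, so I start by asking what that charge allows.

| flask | substrate | partner | free catalyst | temperature | remark | time |
|---|---|---|---|---|---|---|
| delta | 0.095 M | 0.034 M | 6.8 mM | 75 °C | run made earlier |  |
| beta | 0.15 M | 0.034 M | 6.8 mM | 100 °C | run made earlier |  |
| alpha | 0.068 M | 0.034 M | 14 mM | 75 °C | run made earlier |  |
| teal | 0.068 M | 0.0340 M | 6.8 mM | 100 °C |  | 4.0 h |
| grey | 0.068 M | 0.0340 M | 6.8 mM |  | at 80 °C until 50 min, from then on at 120 °C | 4.0 h |
| blue | 0.068 M | 0.0340 M | 6.8 mM | 80 °C |  | 4.0 h |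
| ochre | 0.068 M | 0.0340 M | 6.8 mM | 120 °C |  | 4.0 h |

| run | time / h | product / % |
|---|---|---|
| delta | 1.00 | 21 |
| delta | 3.00 | 37 |
| delta | 5.00 | 31 |
| delta | 8.00 | 38 |
| delta | 15.0 | 38 |
| beta | 0.833 | 24 |
| beta | 1.50 | 23 |
| beta | 2.50 | 24 |
| beta | 3.00 | 23 |
| beta | 4.00 | 20 |
| beta | 5.00 | 22 |
| alpha | 3.00 | 51 |
| alpha | 6.00 | 48 |
| alpha | 10.0 | 48 |
| alpha | 15.0 | 48 |

(readings scatter by 2 percentage points)



1. the flask that comes out highest in amount of product, in percent of the substrate charged, or "all alike" when all lie within 1.5 percentage points (teal / grey / blue / ochre / all alike)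
2. product at the end, in percent of the substrate charged, teal
3. product at the end, in percent of the substrate charged, grey
4. product at the end, in percent of the substrate charged, blue
5. product at the end, in percent of the substrate charged, ochre

How much can form? In the earlier runs the plateau follows the partner. I call the ceiling the partner charged over the substrate charged, 50.0% for these flasks. The ceiling is 35.8% in delta, which reads 38% at its last point; 22.7% in beta, which reads 22%; and 50.0% in alpha, which reads 48%. So I read the partner as the limiting reagent, one to one with the substrate.

Can the catalyst stop short of that? Counting turnovers, the flasks ask 5.00 per catalyst, and beta's last reading already shows 4.85. Alpha, with twice that catalyst, also reads at its ceiling. The catalyst therefore comes back, and the plateaus read at the ceiling with 6.8 mM of it and with 14 mM.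

Is there time? Delta also needs 5.00 turnovers, and it reads 37% by 3.00 h at 75 °C. If the pace follows the substrate, blue's smaller charge stretches that to 4.19 h, about as long as the 4.0 h allowed, and blue is also warmer. Beta reads its ceiling by 0.833 h; stretched the same way for teal's smaller charge at the same temperature, that is 1.84 h, shorter than the 4.0 h allowed. Ochre runs hotter than any earlier run, so no reading tests it, and that there is no loss there is my bare assumption. I expect teal, grey, blue and ochre to stand at the ceiling, within the margin of 1.5 percentage points.

The forecast gives teal 49%, grey 48.5%, blue 46% and ochre 48%, and says “Teal is the safest pick for highest”. It differs from my reckoning most at blue, which it puts below my ceiling.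

Teal gives 50.0%, grey 50.0%, blue 50.0% and ochre 50.0%, so the answer is all alike, not teal.

    substrate + catalyst intermediate A ⇌ catalyst intermediate B (K = 47.0 /M, k = 0.260 /M/s, Ea = 64.0 kJ/mol, ΔH = −45.0 kJ/mol)
    catalyst intermediate C → free catalyst + product (k = 0.160 /s, Ea = 101 kJ/mol)
    catalyst intermediate B → released group + catalyst intermediate C (k = 0.0250 /s, Ea = 95.0 kJ/mol)
    partner + free catalyst ⇌ catalyst intermediate A (K = 1300 /M, k = 0.430 /M/s, Ea = 54.0 kJ/mol, ΔH = −33.0 kJ/mol)
    (constants at 100 °C)

Each of these flasks ends at the ceiling of 50.0%; ochre keeps 50% of its substrate and 0% of its partner. A neighbour of ochre is charged with 0.12 M of substrate and the same partner, which lowers the ceiling to 28.3%. That neighbour gives 28.3%, with 0% of its partner and 72% of its substrate left.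

The runs stem from a simulated flask on assumed constants; noise was put on by code.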